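**Assumption:** the target has no stereocentre and its diaryl ether axes rotate freely, so it is achiral; "single enantiomer" is read as the single constitution given by the SMILES.

## Retrosynthetic overview

1. 1 + 2 → 3: a two-ring phenol made in one step by a new Cu-catalysed reductive O-arylation of a quinone (aryl C–O bond); 3 is used twice.
2. 3 + 4 → 5 (Ullmann C–O coupling): rings F, E and D are in place (A = 2,4,6-trihydroxyphenyl end, F = 3,4,5-trihydroxyphenyl end).
3. 5 → 6 → 7, then + 3 → 8: chain-end C–H borylation, iodination and Ullmann coupling add rings C and B.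
4. 8 + 9 → (10, 11) → 12: the same sequence adds ring A; 12 → 13 by global O-demethylation.
5. No ring is formed: all six benzene rings are bought. All five inter-ring bonds are aryl C–O bonds of one type (an oxygen on a carbon flanked by two oxygens, bonded to C5 of the next 3,4,5-trioxygenated ring).

## Route

Step 1
Reactants: 1 2-(2,6-dimethoxyphenyl)-4,4,5,5-tetramethyl-1,3,2-dioxaborolane; 2 2,6-dimethoxy-1,4-benzoquinone
Product: 3 4-(2,6-dimethoxyphenoxy)-2,6-dimethoxyphenol
Conditions: 1 (1.3 equiv), CuCl (10 mol%), 3,4,7,8-tetramethyl-1,10-phenanthroline (12 mol%), CsF (1.5 equiv, activator, returned as fluoride on work-up), THF–DMF 4:1, Ar, 25 °C, 2 added over 4 h; then H2O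
Reagents that add atoms: none
Why: Proposed new method: fluoride-promoted B-to-Cu transmetalation gives a phenanthroline–Cu(I)–aryl (as in Cu-catalysed electrophilic amination of hindered arylboronates), which attacks the only exposed quinone oxygen, O4 of 2 (O1 is buried between two OMe groups; compare P(III) attack at quinone oxygen), in an aromatisation-driven two-electron oxidative addition to an aryl–Cu(III) aryloxide that undergoes Chan–Lam/Ullmann-type C–O reductive elimination, so the quinone is both oxidant and oxygen partner and the closest known reaction type is the Chan–Lam etherification; no stereocentre is formed.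

Step 2
Reactants: 3 4-(2,6-dimethoxyphenoxy)-2,6-dimethoxyphenol; 4 5-bromo-1,2,3-trimethoxybenzene
Product: 5 5-[4-(2,6-dimethoxyphenoxy)-2,6-dimethoxyphenoxy]-1,2,3-trimethoxybenzene
Conditions: 4 (1.2 equiv), CuI (10 mol%), picolinic acid (20 mol%), K3PO4 (2 equiv), DMSO, 90 °C, Ar
Reagents that add atoms: none
Why: Ullmann-type Cu(I)-catalysed diaryl ether synthesis tolerates di-ortho-substituted phenols, the bromide is unhindered, and under argon the electron-rich phenoxide of 3 is not oxidised; no stereocentre is formed.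

Step 3
Reactants: 5 5-[4-(2,6-dimethoxyphenoxy)-2,6-dimethoxyphenoxy]-1,2,3-trimethoxybenzene; 3 4-(2,6-dimethoxyphenoxy)-2,6-dimethoxyphenol
Product: 8 5-{4-[4-[4-(2,6-dimethoxyphenoxy)-2,6-dimethoxyphenoxy]-2,6-dimethoxyphenoxy]-2,6-dimethoxyphenoxy}-1,2,3-trimethoxybenzene (pentamer), via trimer pinacol boronate 6 (not isolated), via trimer iodide 7 (not isolated)
Conditions: (i) [Ir(cod)OMe]2 (1.5 mol%), dtbpy (3 mol%), B2pin2 (1.0 equiv), THF, 80 °C, then evaporate; (ii) CuI (10 mol%), 1,10-phenanthroline (20 mol%), KI (1.5 equiv), MeOH–H2O 4:1, air, 80 °C, extractive work-up; (iii) 3 (1.3 equiv), CuI (10 mol%), picolinic acid (20 mol%), K3PO4 (2 equiv), DMSO, 90 °C, Ar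
Reagents that add atoms: none
Why: Ir-catalysed C–H borylation is sterically governed and only C4–H of the terminal ring has two ortho hydrogens (every other aryl C–H lies between two oxygen substituents), Cu-mediated ipso-iododeboronation then gives the aryl iodide, and Ullmann-type coupling of it with the hindered phenol 3 forms the C–O bond; no stereocentre is formed.

Step 4
Reactants: 8 5-{4-[4-[4-(2,6-dimethoxyphenoxy)-2,6-dimethoxyphenoxy]-2,6-dimethoxyphenoxy]-2,6-dimethoxyphenoxy}-1,2,3-trimethoxybenzene; 9 2,4,6-trimethoxyphenol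
Product: 12 5-{4-[4-[4-[4-(2,4,6-trimethoxyphenoxy)-2,6-dimethoxyphenoxy]-2,6-dimethoxyphenoxy]-2,6-dimethoxyphenoxy]-2,6-dimethoxyphenoxy}-1,2,3-trimethoxybenzene (per-O-methyl hexamer), via pentamer pinacol boronate 10 (not isolated), via pentamer iodide 11 (not isolated)
Conditions: (i) [Ir(cod)OMe]2 (1.5 mol%), dtbpy (3 mol%), B2pin2 (1.0 equiv), THF, 80 °C, then evaporate; (ii) CuI (10 mol%), 1,10-phenanthroline (20 mol%), KI (1.5 equiv), MeOH–H2O 4:1, air, 80 °C, extractive work-up; (iii) 9 (1.5 equiv), CuI (10 mol%), picolinic acid (20 mol%), K3PO4 (2 equiv), DMSO, 90 °C, Ar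
Reagents that add atoms: none
Why: The same sterically governed chain-end C–H borylation, ipso-iododeboronation and Ullmann-type diaryl ether coupling apply, and the oxygen-free Cu(I) conditions keep the very electron-rich phenoxide of 9 from being oxidised; no stereocentre is formed.

Step 5
Reactants: 12 per-O-methyl hexamer
Product: 13 5-{4-[4-[4-[4-(2,4,6-trihydroxyphenoxy)-2,6-dihydroxyphenoxy]-2,6-dihydroxyphenoxy]-2,6-dihydroxyphenoxy]-2,6-dihydroxyphenoxy}benzene-1,2,3-triol (CNP0187343.0)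
Conditions: BBr3 (45 equiv), CH2Cl2, −78 °C → rt, Ar; then degassed H2O, 0 °C; reversed-phase purification under Ar
Reagents that add atoms: none
Why: Lewis-acid O-demethylation with BBr3 cleaves only the fourteen O–CH3 bonds (bromide attacks methyl), while diaryl ether bonds have no carbon open to SN2 and stay intact; no stereocentre is present.

## Compound list

1 | 2-(2,6-dimethoxyphenyl)-4,4,5,5-tetramethyl-1,3,2-dioxaborolane | COc1cccc(OC)c1B1OC(C)(C)C(C)(C)O1 | starting material
2 | 2,6-dimethoxy-1,4-benzoquinone | COC1=CC(=O)C=C(OC)C1=O | starting material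
3 | 4-(2,6-dimethoxyphenoxy)-2,6-dimethoxyphenol | COc1cccc(OC)c1Oc1cc(OC)c(O)c(OC)c1 | intermediate
4 | 5-bromo-1,2,3-trimethoxybenzene | COc1cc(Br)cc(OC)c1OC | starting material
5 | 5-[4-(2,6-dimethoxyphenoxy)-2,6-dimethoxyphenoxy]-1,2,3-trimethoxybenzene (trimer) | COc1cccc(OC)c1Oc1cc(OC)c(Oc2cc(OC)c(OC)c(OC)c2)c(OC)c1 | intermediate
6 | 2-{4-[2,6-dimethoxy-4-(3,4,5-trimethoxyphenoxy)phenoxy]-3,5-dimethoxyphenyl}-4,4,5,5-tetramethyl-1,3,2-dioxaborolane (trimer pinacol boronate) | COc1cc(B2OC(C)(C)C(C)(C)O2)cc(OC)c1Oc1cc(OC)c(Oc2cc(OC)c(OC)c(OC)c2)c(OC)c1 | intermediate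
7 | 5-[4-(4-iodo-2,6-dimethoxyphenoxy)-2,6-dimethoxyphenoxy]-1,2,3-trimethoxybenzene (trimer iodide) | COc1cc(I)cc(OC)c1Oc1cc(OC)c(Oc2cc(OC)c(OC)c(OC)c2)c(OC)c1 | intermediate
8 | 5-{4-[4-[4-(2,6-dimethoxyphenoxy)-2,6-dimethoxyphenoxy]-2,6-dimethoxyphenoxy]-2,6-dimethoxyphenoxy}-1,2,3-trimethoxybenzene (pentamer) | COc1cccc(OC)c1Oc1cc(OC)c(Oc2cc(OC)c(Oc3cc(OC)c(Oc4cc(OC)c(OC)c(OC)c4)c(OC)c3)c(OC)c2)c(OC)c1 | intermediate
9 | 2,4,6-trimethoxyphenol | COc1cc(OC)c(O)c(OC)c1 | starting material
10 | pentamer pinacol boronate: 8 carrying a 4,4,5,5-tetramethyl-1,3,2-dioxaborolan-2-yl group at C4 (para to the ether oxygen) of its terminal 2,6-dimethoxyphenoxy ring | COc1cc(B2OC(C)(C)C(C)(C)O2)cc(OC)c1Oc1cc(OC)c(Oc2cc(OC)c(Oc3cc(OC)c(Oc4cc(OC)c(OC)c(OC)c4)c(OC)c3)c(OC)c2)c(OC)c1 | intermediate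
11 | 5-{4-[4-[4-(4-iodo-2,6-dimethoxyphenoxy)-2,6-dimethoxyphenoxy]-2,6-dimethoxyphenoxy]-2,6-dimethoxyphenoxy}-1,2,3-trimethoxybenzene (pentamer iodide) | COc1cc(I)cc(OC)c1Oc1cc(OC)c(Oc2cc(OC)c(Oc3cc(OC)c(Oc4cc(OC)c(OC)c(OC)c4)c(OC)c3)c(OC)c2)c(OC)c1 | intermediate
12 | 5-{4-[4-[4-[4-(2,4,6-trimethoxyphenoxy)-2,6-dimethoxyphenoxy]-2,6-dimethoxyphenoxy]-2,6-dimethoxyphenoxy]-2,6-dimethoxyphenoxy}-1,2,3-trimethoxybenzene (per-O-methyl hexamer) | COc1cc(OC)c(Oc2cc(OC)c(Oc3cc(OC)c(Oc4cc(OC)c(Oc5cc(OC)c(Oc6cc(OC)c(OC)c(OC)c6)c(OC)c5)c(OC)c4)c(OC)c3)c(OC)c2)c(OC)c1 | intermediate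
13 | 5-{4-[4-[4-[4-(2,4,6-trihydroxyphenoxy)-2,6-dihydroxyphenoxy]-2,6-dihydroxyphenoxy]-2,6-dihydroxyphenoxy]-2,6-dihydroxyphenoxy}benzene-1,2,3-triol | Oc1cc(O)c(Oc2cc(O)c(Oc3cc(O)c(Oc4cc(O)c(Oc5cc(O)c(Oc6cc(O)c(O)c(O)c6)c(O)c5)c(O)c4)c(O)c3)c(O)c2)c(O)c1 | target

## Step count and risks

Total steps: 5. Longest linear sequence: 5 (steps 1 → 2 → 3 → 4 → 5; compound 3 is made once and used in steps 2 and 3).

Three steps most likely to fail:

**Step 1 (the proposed new method).** The aryl–copper species may instead add to carbon (1,2- or conjugate addition, or OMe displacement), protodeboronate, or arylate O1; the regiochemistry of 3 must be confirmed by HMBC/NOE. The fallback uses known chemistry only, sets out from 2 and returns at 3. Reduce 2 with aqueous Na2S2O4 (EtOAc–H2O) to 2,6-dimethoxybenzene-1,4-diol F1. Then couple F1 with commercial 2-iodo-1,3-dimethoxybenzene under Ullmann conditions (CuI, picolinic acid, K3PO4, DMSO, 100 °C, Ar). Only the unhindered 4-OH of F1 can couple with the di-ortho-substituted aryl iodide, which gives 3 directly.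

**Step 3.** The oxidative iodination could also halogenate the electron-rich rings, and the Ullmann coupling of a hindered phenoxide with an electron-rich iodide may be slow. The fallback sets out from 5 and returns at 8. Borylate 5 to 6 as before, cleave the pinacol ester with NaIO4/NH4OAc in acetone–H2O, and isolate {4-[2,6-dimethoxy-4-(3,4,5-trimethoxyphenoxy)phenoxy]-3,5-dimethoxyphenyl}boronic acid F2. Then join F2 and 3 by Chan–Lam coupling (Cu(OAc)2, pyridine, 4 Å MS, CH2Cl2, dry air, rt, 3 added slowly). This replaces the halide/Cu(I) coupling by an oxidative boronic acid coupling at room temperature.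

**Step 5.** Fourteen methyl ethers must all be cleaved, and the free polyphenol is air-sensitive and hard to separate from partly methylated material. The fallback sets out from 12 and returns at 13. After the BBr3 cleavage, quench and acetylate the crude polyphenol without isolating it (Ac2O, pyridine, DMAP) to the tetradeca-O-acetate of 13 F3. F3 is air-stable and can be chromatographed on silica free of incompletely demethylated species. Methanolysis (cat. NaOMe, degassed MeOH, Ar, then H+ resin) then releases 13.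

## Further compounds

F1 | step 1 | 2,6-dimethoxybenzene-1,4-diol | COc1cc(O)cc(OC)c1O
F2 | step 3 | {4-[2,6-dimethoxy-4-(3,4,5-trimethoxyphenoxy)phenoxy]-3,5-dimethoxyphenyl}boronic acid | COc1cc(B(O)O)cc(OC)c1Oc1cc(OC)c(Oc2cc(OC)c(OC)c(OC)c2)c(OC)c1
F3 | step 5 | tetradeca-O-acetate of 13 | CC(=O)Oc1cc(OC(C)=O)c(Oc2cc(OC(C)=O)c(Oc3cc(OC(C)=O)c(Oc4cc(OC(C)=O)c(Oc5cc(OC(C)=O)c(Oc6cc(OC(C)=O)c(OC(C)=O)c(OC(C)=O)c6)c(OC(C)=O)c5)c(OC(C)=O)c4)c(OC(C)=O)c3)c(OC(C)=O)c2)c(OC(C)=O)c1
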